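**Retrosynthetic overview** (ring A = C1–C6, spiro atom C6, ring B = C6–C11)
1. Target ⇐ i-Bu2AlH reduction of the (4R)-α′-bromo enone ⇐ C4 bromination of the C1-methyl enone ⇐ methyl addition and oxidative 1,3-transposition of a spiro enone that carries C1=O.
2. Ring A ⇐ two-atom ring expansion. The C3–C6 bond of a spiro 3-ethoxycyclobutanone (ring atoms C1, C2, C3, C6) is cleaved and isobutene is inserted as C4–C5. One operation makes C3–C4, the vicinal quaternary C5–C6 bond and the spiro stereocentre.
3. Enabling feature: in ring A the oxygen-bearing C3 and the latent carbonyl C1 stand 1,3 to each other, C1 is bonded to spiro atom C6, and the remainder C4–C5(CH3)2 is an isobutene unit. C1/C2/C3/C6 can therefore be a cyclobutanone whose C3–C6 bond lies between a donor (OEt on C3) and an acceptor (C1=O on C6).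
4. Cyclobutanone ⇐ [2+2] of ethyl vinyl ether with the ketene of trans-4-bromo-3-chloro-4-methylcyclohexanecarboxylic acid ⇐ HBr opening of a chlorolactone ⇐ chlorolactonisation of (R)-4-methylcyclohex-3-enecarboxylic acid ⇐ catalytic asymmetric Diels–Alder reaction of isoprene.
5. Order of ring formation: ring B (Diels–Alder), a temporary lactone ring (made and opened again), the four-membered ring C1/C2/C3/C6, then ring A by its expansion.

Key step: step 7

Assumption: the (S)-prolinol-derived oxazaborolidinium catalyst is taken to give the (R)-ester 3, by analogy with the (S)-catalyst/(R)-cyclohex-3-enecarboxylate pairing for simple dienes. If the sense were opposite, the mirror-image catalyst would be used.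
Remark: the CIP descriptor of C6 switches between S and R along the route only because substituent priorities change. The spatial arrangement stays the same.

Step 1
Reactants: 1 isoprene; 2 2,2,2-trifluoroethyl acrylate
Product: 3 2,2,2-trifluoroethyl (1R)-4-methylcyclohex-3-ene-1-carboxylate
Conditions: (S)-3,3-diphenyl-1-(2-methylphenyl)tetrahydro-1H,3H-pyrrolo[1,2-c][1,3,2]oxazaborole (10 mol %), HN(SO2CF3)2 (8 mol %), CH2Cl2, −20 °C to rt
Reagents that add atoms: none
Why: Enantioselective Diels–Alder reaction under cationic oxazaborolidine catalysis, in which the larger HOMO coefficient at C1 of isoprene gives the para adduct and the catalyst shields one face of the bound acrylate, so the ester-bearing ring carbon is set as R.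

Step 2
Reactants: 3 2,2,2-trifluoroethyl (1R)-4-methylcyclohex-3-ene-1-carboxylate
Product: 4 (1R)-4-methylcyclohex-3-ene-1-carboxylic acid
Conditions: LiOH·H2O, THF/H2O, 0 °C; then 1 M HCl
Reagents that add atoms: lithium hydroxide [Li+].[OH-]
Why: Saponification of the activated trifluoroethyl ester is fast at 0 °C, so the α-stereocentre should not epimerise.

Step 3
Reactants: 4 (1R)-4-methylcyclohex-3-ene-1-carboxylic acid
Product: 5 (1S,4R,6S)-6-chloro-1-methyl-2-oxabicyclo[2.2.2]octan-3-one
Conditions: N-chlorosuccinimide, (CF3)2CHOH/CH2Cl2, 0 °C to rt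
Reagents that add atoms: N-chlorosuccinimide O=C1CCC(=O)N1Cl
Why: Chlorolactonisation, in which the chloronium ion forms on the alkene face away from the carboxyl group and is opened in the Markovnikov sense at the methyl-bearing carbon by the carboxyl oxygen (the only geometry that can bridge), so anti addition fixes the tertiary C–O and the secondary C–Cl, trans to each other, from the one existing stereocentre.

Step 4
Reactants: 5 (1S,4R,6S)-6-chloro-1-methyl-2-oxabicyclo[2.2.2]octan-3-one
Product: 6 (1R,3S,4S)-4-bromo-3-chloro-4-methylcyclohexane-1-carboxylic acid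
Conditions: HBr (33 % in AcOH), CH2Cl2, 0 °C to rt
Reagents that add atoms: hydrogen bromide Br
Why: Acidolytic alkyl–oxygen cleavage of a tertiary lactone with HBr, in which the strained boat lactone ionises at the tertiary carbon, the neighbouring chlorine covers its own face (chloronium-like bridging) and bromide enters anti to it with overall retention, giving the trans tertiary-Br/secondary-Cl array that BrCl addition to the alkene cannot give.

Step 5
Reactants: 6 (1R,3S,4S)-4-bromo-3-chloro-4-methylcyclohexane-1-carboxylic acid
Product: 7 (1R,3S,4S)-4-bromo-3-chloro-4-methylcyclohexane-1-carbonyl chloride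
Conditions: (COCl)2, DMF (cat.), CH2Cl2, 0 °C to rt
Reagents that add atoms: oxalyl chloride O=C(Cl)C(=O)Cl
Why: Standard acid chloride formation with oxalyl chloride and catalytic DMF runs under non-basic conditions that leave both alkyl halides untouched.

Step 6
Reactants: 7 (1R,3S,4S)-4-bromo-3-chloro-4-methylcyclohexane-1-carbonyl chloride; 8 ethyl vinyl ether
Product: 10 (6S,7S)-7-bromo-6-chloro-3-ethoxy-7-methylspiro[3.5]nonan-1-one (mixture at the two cyclobutane stereocentres), via ketene 9 (not isolated)
Conditions: 8 (5 equiv), Et3N (1.5 equiv), MeCN, sealed vessel, 70 °C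
Reagents that add atoms: none
Why: Dehydrochlorination to the dialkylketene and thermal [2+2] ketene–enol ether cycloaddition, in which the ketene carbonyl carbon bonds to the CH2 terminus of the vinyl ether so that OEt ends on the carbon next to the spiro atom, while the two new cyclobutane stereocentres may form as a mixture because both are erased in step 7.

Step 7
Reactants: 10 (6S,7S)-7-bromo-6-chloro-3-ethoxy-7-methylspiro[3.5]nonan-1-one; 11 isobutene
Product: 13 (6S,9S,10S)-9-bromo-10-chloro-5,5,9-trimethylspiro[5.5]undec-2-en-1-one, via ethoxy ketone 12 (not isolated)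
Conditions: 11 (20 equiv, condensed), SnCl4 (0.3 equiv), 2,6-di-tert-butyl-4-methylpyridine (0.1 equiv), CH2Cl2, −78 to −40 °C; excess 11 vented; then p-TsOH·H2O (0.3 equiv), rt
Reagents that add atoms: none
Why: Proposed new method: SnCl4 binds the C1 carbonyl of 10, the strained C3–C6 bond (pushed by the ethoxy group on C3, pulled by the carbonyl next to C6) breaks heterolytically to a C6=C1 tin enolate tethered to a C3 oxocarbenium ion, isobutene adds with its CH2 terminus (C4) to C3 in the Markovnikov sense, and the tertiary C5 cation is captured by enolate carbon C6, so C4–C5 is inserted and the four-membered ring grows to the six-membered ring A of 12, which loses ethanol in the acid finish to give 13. The closest known reaction type is the Lewis-acid-mediated formal [4+2] cycloaddition of 3-alkoxycyclobutanones with allylsilanes, silyl enol ethers and carbonyl compounds, and the last bond is an intramolecular case of the Lewis-acid α-tert-alkylation of enol derivatives; what is new is a plain 1,1-dialkylalkene as the two-atom partner, defensible because isobutene is about as nucleophilic as allyltrimethylsilane. Ring A closes in the 6-(enolendo) mode, the enolate carbon attacking a trigonal carbenium centre, which is geometrically favoured. The only lasting new stereocentre is spiro atom C6: once C6 is trigonal, ring B rests in the chair with equatorial C9 methyl and axial C9–Br and C10–Cl, the axial chlorine closes the axial face of the exocyclic enolate, and C5 bonds along the equatorial trajectory anti to chlorine in an early, fast ion-pair collapse that copies this conformer, while C3 of 12 forms as a mixture and is erased. The step needs C- over O-alkylation (the tertiary enol ether from O-attack re-ionises under SnCl4, the ketone does not), capture over proton loss and over isobutene oligomerisation (large excess of alkene, hindered pyridine as proton trap, low temperature), and survival of the tertiary bromide, whose ionisation is retarded by the vicinal chlorine.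

Step 8
Reactants: 13 (6S,9S,10S)-9-bromo-10-chloro-5,5,9-trimethylspiro[5.5]undec-2-en-1-one
Product: 14 (6S,9S,10S)-9-bromo-10-chloro-1,5,5,9-tetramethylspiro[5.5]undec-2-en-1-ol (either C1 epimer)
Conditions: MeLi, CeCl3 (dried), THF, −78 °C; then sat. aq. NH4Cl
Reagents that add atoms: methyllithium [Li]C
Why: 1,2-Addition of a weakly basic organocerium reagent to the hindered enone is chosen to avoid γ-deprotonation and E2 loss of HBr, and the new carbinol centre C1 may form as either epimer because step 9 destroys it.

Step 9
Reactants: 14 (6S,9S,10S)-9-bromo-10-chloro-1,5,5,9-tetramethylspiro[5.5]undec-2-en-1-ol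
Product: 15 (6S,9S,10S)-9-bromo-10-chloro-1,5,5,9-tetramethylspiro[5.5]undec-1-en-3-one
Conditions: pyridinium chlorochromate C5H5NH[CrO3Cl], 4 Å molecular sieves, CH2Cl2, rt
Reagents that add atoms: pyridinium chlorochromate [O-][Cr](=O)(=O)Cl.c1cc[nH+]cc1
Why: Oxidative 1,3-transposition of a tertiary allylic alcohol (Babler–Dauben oxidation), in which the chromate ester shifts [3,3] from crowded C1 to open C3 and is oxidised there, placing the methyl-bearing alkene at C1=C2 and the carbonyl (oxygen from chromate) at C3.

Step 10
Reactants: 15 (6S,9S,10S)-9-bromo-10-chloro-1,5,5,9-tetramethylspiro[5.5]undec-1-en-3-one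
Product: 17 (4R,6R,9S,10S)-4,9-dibromo-10-chloro-1,5,5,9-tetramethylspiro[5.5]undec-1-en-3-one, via silyl dienol ether 16 (not isolated)
Conditions: LiN(i-Pr)2 (1.05 equiv), Me3SiCl, THF, −78 °C; then N-bromosuccinimide, THF, −78 to 0 °C
Reagents that add atoms: N-bromosuccinimide O=C1CCC(=O)N1Br
Why: Kinetic α′-deprotonation of the isophorone-type enone at C4 and silylation give the cross-conjugated silyl dienol ether, which NBS brominates at C4 (electrophilic α-halogenation of an enol silane) along the axial trajectory anti to the pseudo-axial C5 methyl group, the bromide settling equatorial on the C11 side (4R); because ring B is remote the bias may be modest, but C4 is epimerisable through the enol, so the (4S) epimer can be separated and re-equilibrated.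

Step 11
Reactants: 17 (4R,6R,9S,10S)-4,9-dibromo-10-chloro-1,5,5,9-tetramethylspiro[5.5]undec-1-en-3-one
Product: 18 (3S,4R,6R,9S,10S)-4,9-dibromo-10-chloro-1,5,5,9-tetramethylspiro[5.5]undec-1-en-3-ol
Conditions: i-Bu2AlH, CH2Cl2/toluene, −78 °C; then aq. potassium sodium tartrate
Reagents that add atoms: none
Why: 1,2-Reduction of the α′-bromo enone with i-Bu2AlH, in which the axial C5 methyl group blocks the axial trajectory, so hydride arrives from the opposite, equatorial side and gives the axial C3 alcohol cis to the equatorial C4 bromide (3S).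

**Compound list**
1 | isoprene (2-methylbuta-1,3-diene) | C=CC(C)=C | starting material
2 | 2,2,2-trifluoroethyl acrylate | C=CC(=O)OCC(F)(F)F | starting material
3 | 2,2,2-trifluoroethyl (1R)-4-methylcyclohex-3-ene-1-carboxylate | O=C(OCC(F)(F)F)[C@@H]1CCC(C)=CC1 | intermediate
4 | (1R)-4-methylcyclohex-3-ene-1-carboxylic acid | OC(=O)[C@@H]1CCC(C)=CC1 | intermediate
5 | (1S,4R,6S)-6-chloro-1-methyl-2-oxabicyclo[2.2.2]octan-3-one | O=C1O[C@@]2(C)CC[C@@H]1C[C@@H]2Cl | intermediate
6 | (1R,3S,4S)-4-bromo-3-chloro-4-methylcyclohexane-1-carboxylic acid | OC(=O)[C@@H]1CC[C@](C)(Br)[C@@H](Cl)C1 | intermediate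
7 | (1R,3S,4S)-4-bromo-3-chloro-4-methylcyclohexane-1-carbonyl chloride | ClC(=O)[C@@H]1CC[C@](C)(Br)[C@@H](Cl)C1 | intermediate
8 | ethyl vinyl ether | C=COCC | starting material
9 | [(3S,4S)-4-bromo-3-chloro-4-methylcyclohexylidene]methanone (ketene) | O=C=C1CC[C@](C)(Br)[C@@H](Cl)C1 | intermediate
10 | (6S,7S)-7-bromo-6-chloro-3-ethoxy-7-methylspiro[3.5]nonan-1-one (mixture at C3 and C4) | O=C1CC(OCC)C12CC[C@](C)(Br)[C@@H](Cl)C2 | intermediate
11 | isobutene (2-methylpropene) | CC(C)=C | starting material
12 | (6S,9S,10S)-9-bromo-10-chloro-3-ethoxy-5,5,9-trimethylspiro[5.5]undecan-1-one (mixture at C3) | O=C1CC(OCC)CC(C)(C)[C@@]12CC[C@](C)(Br)[C@@H](Cl)C2 | intermediate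
13 | (6S,9S,10S)-9-bromo-10-chloro-5,5,9-trimethylspiro[5.5]undec-2-en-1-one | O=C1C=CCC(C)(C)[C@@]12CC[C@](C)(Br)[C@@H](Cl)C2 | intermediate
14 | (6S,9S,10S)-9-bromo-10-chloro-1,5,5,9-tetramethylspiro[5.5]undec-2-en-1-ol (either C1 epimer) | CC1(O)C=CCC(C)(C)[C@@]12CC[C@](C)(Br)[C@@H](Cl)C2 | intermediate
15 | (6S,9S,10S)-9-bromo-10-chloro-1,5,5,9-tetramethylspiro[5.5]undec-1-en-3-one | CC1=CC(=O)CC(C)(C)[C@@]12CC[C@](C)(Br)[C@@H](Cl)C2 | intermediate
16 | [(6R,9S,10S)-9-bromo-10-chloro-1,5,5,9-tetramethylspiro[5.5]undeca-1,3-dien-3-yl]oxy(trimethyl)silane | CC1=CC(O[Si](C)(C)C)=CC(C)(C)[C@@]12CC[C@](C)(Br)[C@@H](Cl)C2 | intermediate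
17 | (4R,6R,9S,10S)-4,9-dibromo-10-chloro-1,5,5,9-tetramethylspiro[5.5]undec-1-en-3-one | CC1=CC(=O)[C@H](Br)C(C)(C)[C@@]12CC[C@](C)(Br)[C@@H](Cl)C2 | intermediate
18 | (3S,4R,6R,9S,10S)-4,9-dibromo-10-chloro-1,5,5,9-tetramethylspiro[5.5]undec-1-en-3-ol | CC1=C[C@H](O)[C@H](Br)C(C)(C)[C@@]12CC[C@](C)(Br)[C@@H](Cl)C2 | target

Total step count: 11. Longest linear sequence: 11 steps (1 → 18).

**Steps most likely to fail**

**Step 7.**
- What may go wrong:
  - proton loss from the tertiary C5 cation instead of C5–C6 bond formation;
  - oligomerisation of isobutene;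
  - drift of the ring-opened zwitterion by proton transfer to an acyclic β-ethoxy enone;
  - erosion of facial selectivity at C6;
  - ionisation of the tertiary bromide.
- The fallback sets out from 7, comes back at 13, uses known reactions only, and still builds ring A by ring expansion.
- Ketene 9 is generated as in step 6 and joined to isobutene 11 in a Lewis-acid-promoted ketene–alkene [2+2] cycloaddition (EtAlCl2, CH2Cl2, −78 °C). This forms C5–C6 on the same equatorial face and gives the 3,3-dimethylcyclobutanone F1.
- Diazomethane homologation (Et2O/MeOH, 0 °C, migration of the CH2 carbon) gives the cyclopentanone F2.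
- Me3SiOTf/Et3N gives the only possible silyl enol ether F3.
- Simmons–Smith cyclopropanation (Et2Zn, CH2I2) gives the siloxycyclopropane F4.
- FeCl3 in DMF (Ito–Saegusa ring expansion, five to six atoms) opens the internal cyclopropane bond to the β-chloro ketone F5.
- NaOAc in MeOH eliminates HCl to give 13.

**Step 10.**
- What may go wrong:
  - poor facial selectivity at C4, because the stereocentres of ring B are remote from the reacting face;
  - competing γ-deprotonation;
  - base-induced loss of HBr from C9.
- The fallback sets out from 15 and comes back at 18.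
- Compound 15 is brominated without regard to C4 (same enol silane, or phenyltrimethylammonium tribromide in THF) to the C4-epimeric bromo enone F6.
- An NADPH-dependent ketoreductase (short-chain dehydrogenase/reductase class, chosen from a panel) is applied with glucose/glucose dehydrogenase recycling, phosphate buffer pH 7.5–8, DMSO co-solvent, 30 °C. It reduces only the (4R) epimer, from one carbonyl face, while the epimers interconvert through the enol.
- This dynamic reductive kinetic resolution lets the protein set both C3 and C4.

**Step 8.**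
- What may go wrong:
  - γ-deprotonation instead of addition at the hindered carbonyl;
  - elimination or reductive loss of the vicinal halogens under the organometallic reagent.
- The fallback sets out from 13 and comes back at 17.
- Soft enolisation with (CF3SO2)2O and 2,6-di-tert-butyl-4-methylpyridine (CH2Cl2, 0 °C) gives the dienyl triflate F7.
- Negishi methylation (Me2Zn, Pd(PPh3)4, THF) gives the 1-methyl diene F8.
- NBS in aqueous acetone attacks the diene terminus C4, and water enters at C3 of the allyl cation, giving the bromohydrin F9 as a stereoisomer mixture.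
- Dess–Martin periodinane oxidises F9 to 17, whose C4 epimers are separated and equilibrated as in step 10.

**Further compounds**
F1 | step 7 | (4S,6S,7S)-7-bromo-6-chloro-3,3,7-trimethylspiro[3.5]nonan-1-one | O=C1CC(C)(C)[C@@]12CC[C@](C)(Br)[C@@H](Cl)C2
F2 | step 7 | (5S,7S,8S)-8-bromo-7-chloro-4,4,8-trimethylspiro[4.5]decan-1-one | O=C1CCC(C)(C)[C@@]12CC[C@](C)(Br)[C@@H](Cl)C2
F3 | step 7 | [(5S,7S,8S)-8-bromo-7-chloro-4,4,8-trimethylspiro[4.5]dec-1-en-1-yl]oxy(trimethyl)silane | C[Si](C)(C)OC1=CCC(C)(C)[C@@]12CC[C@](C)(Br)[C@@H](Cl)C2
F4 | step 7 | siloxycyclopropane from F3: 4'-bromo-3'-chloro-3,3,4'-trimethyl-1-(trimethylsilyloxy)spiro[bicyclo[3.1.0]hexane-2,1'-cyclohexane] | C[Si](C)(C)OC12CC1CC(C)(C)[C@@]23CC[C@](C)(Br)[C@@H](Cl)C3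
F5 | step 7 | (6S,9S,10S)-9-bromo-3,10-dichloro-5,5,9-trimethylspiro[5.5]undecan-1-one (mixture at C3) | O=C1CC(Cl)CC(C)(C)[C@@]12CC[C@](C)(Br)[C@@H](Cl)C2
F6 | step 10 | (6R,9S,10S)-4,9-dibromo-10-chloro-1,5,5,9-tetramethylspiro[5.5]undec-1-en-3-one (C4 epimer mixture) | CC1=CC(=O)C(Br)C(C)(C)[C@@]12CC[C@](C)(Br)[C@@H](Cl)C2
F7 | step 8 | (6S,9S,10S)-9-bromo-10-chloro-5,5,9-trimethylspiro[5.5]undeca-1,3-dien-1-yl trifluoromethanesulfonate | O=S(=O)(OC1=CC=CC(C)(C)[C@@]12CC[C@](C)(Br)[C@@H](Cl)C2)C(F)(F)F
F8 | step 8 | (6R,9S,10S)-9-bromo-10-chloro-1,5,5,9-tetramethylspiro[5.5]undeca-1,3-diene | CC1=CC=CC(C)(C)[C@@]12CC[C@](C)(Br)[C@@H](Cl)C2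
F9 | step 8 | (6R,9S,10S)-4,9-dibromo-10-chloro-1,5,5,9-tetramethylspiro[5.5]undec-1-en-3-ol (mixture at C3 and C4) | CC1=CC(O)C(Br)C(C)(C)[C@@]12CC[C@](C)(Br)[C@@H](Cl)C2
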